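**Retrosynthetic overview**
- The only carbocycle is the cyclohexa-2,5-dienone C1(=O)–C2(allyl)=C3H–C4(OMe)(C8)–C5(OMe)=C6H, with the side chain C8H(CH3)–C7H(OAc)–veratryl. Every ring bond except C2=C3 ends at an oxygen-bearing carbon. C2=C3 is therefore cut to a C4 vinyl group and a C2 methylidene, and the ring is closed last by ring-closing metathesis.
- In the acyclic (E)-5-methoxy dienone, C5–OMe comes from methanol addition to a C5≡C6 alkynone. C6–C1 comes from acyl Sonogashira coupling of a C4 ethynyl block with 2-methylidenepent-4-enoyl chloride.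
- C4 (R) comes from chelate-controlled alkynylation of a C4 vinyl ketone followed by O-methylation. C7/C8 (R,R, syn) come from an Evans aldol reaction of veratraldehyde.
- C7–OH travels as a SEM ether, which chelates and leaves with fluoride; an oxidatively cleaved benzyl-type ether would not be selective next to the veratryl carbinol. It becomes the acetate at the alkyne stage, before any Michael acceptor exists.

Key step: step 13

Remark on the chemistry: in this numbering the SMILES descriptors translate to 4R, 7R, 8R. The 7R,8R pair is the syn-aldol relationship, which calls for the (R)-configured auxiliary.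

**Step 1**
Reactants: 1 (4R)-4-benzyl-3-propanoyl-1,3-oxazolidin-2-one; 2 veratraldehyde (3,4-dimethoxybenzaldehyde)
Product: 4 (4R)-4-benzyl-3-[(2R,3R)-3-(3,4-dimethoxyphenyl)-3-hydroxy-2-methylpropanoyl]-1,3-oxazolidin-2-one (7,8-syn aldol adduct), via Z-dibutylboron enolate 3 (not isolated)
Conditions: Bu2BOTf, Et3N, CH2Cl2, 0 °C; 2, −78 → 0 °C; then H2O2, MeOH, pH 7 buffer, 0 °C
Reagents that add atoms: none
Why: Evans boron syn-aldol reaction, in which the Z-enolate reacts through a closed Zimmerman–Traxler chair while the benzyl group of the dipole-opposed (R)-auxiliary blocks one enolate face, so that C8 (R) and C7 (R) should be set together as the syn pair.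

**Step 2**
Reactants: 4 syn aldol adduct
Product: 5 (2R,3R)-3-(3,4-dimethoxyphenyl)-3-hydroxy-N-methoxy-N,2-dimethylpropanamide
Conditions: MeNH(OMe)·HCl, AlMe3, CH2Cl2, −10 °C → rt; aq. potassium sodium tartrate
Reagents that add atoms: N,O-dimethylhydroxylamine hydrochloride, CNOC.Cl
Why: Aluminium amide transamination (Weinreb amide synthesis) is steered to the exocyclic acyl group by the aluminium alkoxide of the free C7–OH, leaves C7 and C8 untouched and returns the auxiliary.

**Step 3**
Reactants: 5 hydroxy Weinreb amide
Product: 6 (2R,3R)-3-(3,4-dimethoxyphenyl)-N-methoxy-N,2-dimethyl-3-{[2-(trimethylsilyl)ethoxy]methoxy}propanamide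
Conditions: SEMCl, iPr2NEt, Bu4NI (cat.), CH2Cl2, 0 → 35 °C
Reagents that add atoms: 2-(trimethylsilyl)ethoxymethyl chloride, C[Si](C)(C)CCOCCl
Why: O-alkylation with a chloromethyl ether under amine base avoids retro-aldol cleavage and installs an acetal-type group that can chelate magnesium in step 5 and leaves with fluoride, whereas DDQ cleavage of a p-methoxybenzyl ether would also attack the more electron-rich veratryl carbinol position C7.

**Step 4**
Reactants: 6 SEM-protected Weinreb amide; 7 vinylmagnesium bromide
Product: 8 (4R,5R)-5-(3,4-dimethoxyphenyl)-4-methyl-5-{[2-(trimethylsilyl)ethoxy]methoxy}pent-1-en-3-one (C4 vinyl ketone)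
Conditions: 7, THF, −20 → 0 °C; inverse quench into cold 1 M HCl
Reagents that add atoms: none
Why: Weinreb ketone synthesis, in which the five-membered magnesium chelate stops the reaction after one addition and the inverse acidic quench protonates the released N,O-dimethylhydroxylamine before it can add to the new vinyl ketone, with C8 kept intact at low temperature.

**Step 5**
Reactants: 8 C4 vinyl ketone; 9 ethynyltrimethylsilane
Product: 11 (3R,4R,5R)-5-(3,4-dimethoxyphenyl)-4-methyl-5-{[2-(trimethylsilyl)ethoxy]methoxy}-3-[(trimethylsilyl)ethynyl]pent-1-en-3-ol (C4 tertiary alcohol), via alkynylmagnesium bromide 10 (not isolated)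
Conditions: 9, EtMgBr, Et2O, 0 °C → rt; then 8, CH2Cl2–Et2O, −78 → −30 °C; aq. NH4Cl
Reagents that add atoms: none
Why: Chelation-controlled (Cram chelate) 1,2-addition, in which magnesium in the weakly coordinating medium ties the C4 carbonyl oxygen to the C7 acetal oxygen in a six-membered chelate that carries the C8 methyl and C7 aryl groups of the syn substrate on the same face, so that the acetylide should enter from the opposite face and give 4R.

**Step 6**
Reactants: 11 C4 tertiary alcohol
Product: 12 (3R,4R,5R)-configured C4 methyl ether of 11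
Conditions: NaH, MeI, THF–DMF (4:1), 0 °C → rt
Reagents that add atoms: iodomethane, CI
Why: Williamson ether synthesis on a tertiary alkoxide flanked only by slim vinyl and alkynyl groups, under conditions to which the SEM acetal and the C–Si bond are stable and which do not touch the C–O bond at C4.

**Step 7**
Reactants: 12 C4 methyl ether
Product: 13 (1R,2R,3R)-1-(3,4-dimethoxyphenyl)-3-ethynyl-3-methoxy-2-methylpent-4-en-1-ol
Conditions: Bu4NF (excess), DMPU–THF, 4 Å molecular sieves, 60 °C
Reagents that add atoms: none
Why: Fluoride-induced desilylation cleaves the alkynyl C–Si bond at once and, on warming in the dipolar medium, attacks the SEM silicon so that ethene and formaldehyde are lost by fragmentation, which frees C7–OH without acid or oxidant and spares the ionisable C4 and C7 positions.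

**Step 8**
Reactants: 13 alkynol
Product: 14 (1R,2R,3R)-1-(3,4-dimethoxyphenyl)-3-ethynyl-3-methoxy-2-methylpent-4-en-1-yl acetate
Conditions: Ac2O, pyridine, DMAP (cat.), CH2Cl2, rt
Reagents that add atoms: acetic anhydride, CC(=O)OC(C)=O
Why: DMAP-catalysed O-acylation of the only hydroxyl group, done here because all later steps are neutral or only catalytically basic and because a free C7–OH would add in a 5-exo mode to C5 once the alkynone or the vinylogous ester is present.

**Step 9**
Reactants: 15 allylmalonic acid
Product: 16 2-methylidenepent-4-enoic acid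
Conditions: (CH2O)n, Et2NH, EtOAc, reflux
Reagents that add atoms: formaldehyde (as paraformaldehyde), C=O
Why: Decarboxylative Mannich methylenation (Knoevenagel–Doebner type), in which the malonic acid adds to the iminium ion from formaldehyde and diethylamine and loss of CO2 with expulsion of the amine gives the α-substituted acrylic acid.

**Step 10**
Reactants: 16 2-methylidenepent-4-enoic acid
Product: 17 2-methylidenepent-4-enoyl chloride (used crude, stabilised with BHT)
Conditions: (COCl)2, DMF (cat.), CH2Cl2, 0 °C → rt
Reagents that add atoms: oxalyl chloride, O=C(Cl)C(=O)Cl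
Why: Acid chloride formation through the chloroiminium species from DMF and oxalyl chloride runs at or below room temperature with gaseous co-products only, which suits a polymerisable acryloyl chloride.

**Step 11**
Reactants: 14 alkyne acetate; 17 2-methylidenepent-4-enoyl chloride
Product: 18 (1R,2R,3R)-1-(3,4-dimethoxyphenyl)-3-ethenyl-3-methoxy-2-methyl-7-methylidene-6-oxodec-9-en-4-yn-1-yl acetate (cross-conjugated alkynone)
Conditions: PdCl2(PPh3)2 (2 mol %), CuI (4 mol %), Et3N (1.2 equiv), THF, rt
Reagents that add atoms: none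
Why: Acyl Sonogashira coupling, in which oxidative addition of the acid chloride to zerovalent palladium, transmetalation from the copper acetylide of 14 and reductive elimination form C6–C1 under amine-base conditions that spare the acetate, the tertiary ether and the stereocentres.

**Step 12**
Reactants: 18 cross-conjugated alkynone
Product: 19 (1R,2R,3R,4E)-1-(3,4-dimethoxyphenyl)-3-ethenyl-3,4-dimethoxy-2-methyl-7-methylidene-6-oxodeca-4,9-dien-1-yl acetate (acyclic E β-methoxy dienone)
Conditions: MeOH (3 equiv), PMe3 (10 mol %), CH2Cl2, 0 °C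
Reagents that add atoms: methanol, CO
Why: Phosphine-catalysed oxa-Michael (hydroxyl–yne) addition, in which catalytic methoxide adds irreversibly to alkynone carbon C5 while its addition to the α-branched C2 methylidene is reversible and disfavoured by the small excess of methanol, the allenolate is protonated at C6 from the side of the small methoxy group rather than of quaternary C4 so that C4 and C1 should end up cis (E), and the acetate never meets stoichiometric base.

**Step 13**
Reactants: 19 acyclic E β-methoxy dienone
Product: 20 (1R,2R)-1-(3,4-dimethoxyphenyl)-2-[(1R)-1,6-dimethoxy-4-oxo-3-(prop-2-en-1-yl)cyclohexa-2,5-dien-1-yl]propyl acetate (target)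
Conditions: second-generation Grubbs catalyst RuCl2(=CHPh)(PCy3)(SIMes) (10 mol %, two portions), 1,4-benzoquinone (20 mol %), toluene, 0.001 M, 80 °C, argon
Reagents that add atoms: none
Why: The reaction is olefin metathesis by the Chauvin mechanism, and the catalyst will exchange fastest with the unhindered allyl terminus, but that alkylidene has no productive partner (closure onto the C2 methylidene would mean a three-membered ring and closure onto the C4 vinyl group a cyclooctadienone), so at this dilution it is a resting state and the productive carbene is the one formed more slowly at C3 of the C4 vinyl group. This Ru=C3 alkylidene adds to the C2 methylidene through a ruthenacyclobutane whose cycloreversion forms C2=C3 and a ruthenium methylidene, so ethene is the only co-product and the carbocycle C1–C6 closes in a six-membered ring-closing mode between a monosubstituted alkene and a 1,1-disubstituted, acyl-bearing alkene. The closest known reactions are ring-closing metatheses of allylic ethers or carbinols carrying α-substituted acryloyl units, which give 2-substituted cyclohexenones and butenolides, and of cross-conjugated trienones, which give cyclohexadienones. No stereocentre is made, C4, C7 and C8 are spectators, and quaternary C4 keeps the dienone from tautomerising to a phenol. Selectivity among the three terminal alkenes rests on ring size, on the E geometry at C5=C6 that puts both reacting arms on the same side of that bond, on the geminal substitution at C4, and on the inertness of the trisubstituted, carbonyl-conjugated C2=C3 bond, whereas any dimer or eight-membered ring keeps a reactive 1,2-disubstituted alkene and can re-enter the cycle. 1,4-Benzoquinone intercepts ruthenium hydrides that would draw the skipped diene of the C2 allyl group into conjugation.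

**Compound list**
1 | (4R)-4-benzyl-3-propanoyl-1,3-oxazolidin-2-one | CCC(=O)N1C(=O)OC[C@H]1Cc1ccccc1 | starting material
2 | veratraldehyde | COc1ccc(C=O)cc1OC | starting material
3 | Z-dibutylboron enolate of 1 | C/C=C(\OB(CCCC)CCCC)N1C(=O)OC[C@H]1Cc1ccccc1 | intermediate
4 | (4R)-4-benzyl-3-[(2R,3R)-3-(3,4-dimethoxyphenyl)-3-hydroxy-2-methylpropanoyl]-1,3-oxazolidin-2-one | O=C([C@H](C)[C@@H](O)c1ccc(OC)c(OC)c1)N1C(=O)OC[C@H]1Cc1ccccc1 | intermediate
5 | (2R,3R)-3-(3,4-dimethoxyphenyl)-3-hydroxy-N-methoxy-N,2-dimethylpropanamide | CON(C)C(=O)[C@H](C)[C@@H](O)c1ccc(OC)c(OC)c1 | intermediate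
6 | SEM ether of 5 | CON(C)C(=O)[C@H](C)[C@@H](OCOCC[Si](C)(C)C)c1ccc(OC)c(OC)c1 | intermediate
7 | vinylmagnesium bromide | C=C[Mg]Br | starting material
8 | (4R,5R)-5-(3,4-dimethoxyphenyl)-4-methyl-5-{[2-(trimethylsilyl)ethoxy]methoxy}pent-1-en-3-one | C=CC(=O)[C@H](C)[C@@H](OCOCC[Si](C)(C)C)c1ccc(OC)c(OC)c1 | intermediate
9 | ethynyltrimethylsilane | C#C[Si](C)(C)C | starting material
10 | [(trimethylsilyl)ethynyl]magnesium bromide | C[Si](C)(C)C#C[Mg]Br | intermediate
11 | (3R,4R,5R)-5-(3,4-dimethoxyphenyl)-4-methyl-5-{[2-(trimethylsilyl)ethoxy]methoxy}-3-[(trimethylsilyl)ethynyl]pent-1-en-3-ol | C=C[C@@](O)([C@H](C)[C@@H](OCOCC[Si](C)(C)C)c1ccc(OC)c(OC)c1)C#C[Si](C)(C)C | intermediate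
12 | C4 methyl ether of 11 | C=C[C@@](OC)([C@H](C)[C@@H](OCOCC[Si](C)(C)C)c1ccc(OC)c(OC)c1)C#C[Si](C)(C)C | intermediate
13 | (1R,2R,3R)-1-(3,4-dimethoxyphenyl)-3-ethynyl-3-methoxy-2-methylpent-4-en-1-ol | C=C[C@@](OC)([C@H](C)[C@@H](O)c1ccc(OC)c(OC)c1)C#C | intermediate
14 | (1R,2R,3R)-1-(3,4-dimethoxyphenyl)-3-ethynyl-3-methoxy-2-methylpent-4-en-1-yl acetate | C=C[C@@](OC)([C@H](C)[C@@H](OC(C)=O)c1ccc(OC)c(OC)c1)C#C | intermediate
15 | allylmalonic acid | C=CCC(C(=O)O)C(=O)O | starting material
16 | 2-methylidenepent-4-enoic acid | C=CCC(=C)C(=O)O | intermediate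
17 | 2-methylidenepent-4-enoyl chloride | C=CCC(=C)C(=O)Cl | intermediate
18 | (1R,2R,3R)-1-(3,4-dimethoxyphenyl)-3-ethenyl-3-methoxy-2-methyl-7-methylidene-6-oxodec-9-en-4-yn-1-yl acetate | C=C[C@@](OC)([C@H](C)[C@@H](OC(C)=O)c1ccc(OC)c(OC)c1)C#CC(=O)C(=C)CC=C | intermediate
19 | (1R,2R,3R,4E)-1-(3,4-dimethoxyphenyl)-3-ethenyl-3,4-dimethoxy-2-methyl-7-methylidene-6-oxodeca-4,9-dien-1-yl acetate | C=C[C@@](OC)([C@H](C)[C@@H](OC(C)=O)c1ccc(OC)c(OC)c1)/C(OC)=C\C(=O)C(=C)CC=C | intermediate
20 | (1R,2R)-1-(3,4-dimethoxyphenyl)-2-[(1R)-1,6-dimethoxy-4-oxo-3-(prop-2-en-1-yl)cyclohexa-2,5-dien-1-yl]propyl acetate | C=CCC1=C[C@@](OC)([C@H](C)[C@@H](OC(C)=O)c2ccc(OC)c(OC)c2)C(OC)=CC1=O | target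

**Step count**
Total step count: 13. Longest linear sequence: 11 (steps 1–8, 11, 12, 13).

**Steps most likely to fail**

Step 13 (key step). Loading of ruthenium at the neopentyl-like C4 vinyl group may be too slow. Intermolecular coupling through the allyl terminus, closure to the eight-membered ring or catalyst decay could then take over.

The fallback is a relay ring-closing metathesis that sets out from 6 and comes back at 20. Takai olefination of commercial hex-5-enal (CHI3, CrCl2, THF) gives (E)-1-iodohepta-1,6-diene F1. Iodine–lithium exchange (t-BuLi, Et2O, −78 °C) gives (E)-hepta-1,6-dien-1-yllithium F2, which reacts with 6 to give the E-enone F3. The operations of steps 5 to 8, 11 and 12 are then repeated in this series. Reagent 10 gives the tertiary alcohol F4, NaH/MeI gives the methyl ether F5, Bu4NF gives the alkynol F6, and Ac2O gives the acetate F7. Coupling with 17 under PdCl2(PPh3)2/CuI gives the alkynone F8, and MeOH/PMe3 gives the relay substrate F9. The same catalyst now enters at the unhindered end of the tether, expels cyclopentene and is thereby placed on C3. From there the closure onto the C2 methylidene gives 20.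

Step 12. Methanol or the phosphine may add to the C2 methylidene in competition with C5. The allenolate may also be protonated from the wrong side, which gives the Z enol ether whose arms cannot meet.

The fallback introduces the methylidene only after the enol ether; it sets out from 14 and comes back at 19. Compound 14 is coupled (PdCl2(PPh3)2, CuI, Et3N, THF) with commercial pent-4-enoyl chloride to give the alkynone F10, which has one acceptor site only. MeOH/PMe3 gives the E enol ether F11. Soft enolisation (TMSOTf, Et3N, CH2Cl2, −78 → 0 °C) gives the 2-silyloxydiene F12. Dimethyl(methylidene)ammonium iodide attacks its terminus C2 to give the Mannich base F13 as a mixture at C2, which has no consequence. MeI gives the methiodide F14, and aq. NaHCO3/CH2Cl2 eliminates trimethylamine to give 19.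

Step 5. Incomplete chelation would mean poor facial selectivity at C4, and enolisation or conjugate addition of the vinyl ketone may compete.

The fallback reverses the order of the two C4 substituents and relies on Felkin–Anh control with a non-chelating silyl ether; it sets out from 5 and comes back at 13. TBSOTf/2,6-lutidine gives the silyl ether F15, and reagent 10 converts it into the alkynyl ketone F16. Reagent 7 in THF at −78 °C adds to the carbonyl face opposite to the one opened by a chelate. Because the resident and incoming groups are exchanged, this leads to the same 4R configuration in the tertiary alcohol F17. MeOTf/2,6-di-tert-butylpyridine gives the methyl ether F18 under neutral conditions that prevent silyl migration. Bu4NF removes both silyl groups and gives 13.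

**Further compounds**
F1 | step 13 | (E)-1-iodohepta-1,6-diene | I/C=C/CCCC=C
F2 | step 13 | (E)-hepta-1,6-dien-1-yllithium | [Li]/C=C/CCCC=C
F3 | step 13 | (1R,2R,4E)-1-(3,4-dimethoxyphenyl)-2-methyl-1-{[2-(trimethylsilyl)ethoxy]methoxy}deca-4,9-dien-3-one | C=CCCC/C=C/C(=O)[C@H](C)[C@@H](OCOCC[Si](C)(C)C)c1ccc(OC)c(OC)c1
F4 | step 13 | analogue of 11 with (E)-hepta-1,6-dienyl in place of vinyl at C4 | C=CCCC/C=C/[C@@](O)([C@H](C)[C@@H](OCOCC[Si](C)(C)C)c1ccc(OC)c(OC)c1)C#C[Si](C)(C)C
F5 | step 13 | analogue of 12 with (E)-hepta-1,6-dienyl at C4 | C=CCCC/C=C/[C@@](OC)([C@H](C)[C@@H](OCOCC[Si](C)(C)C)c1ccc(OC)c(OC)c1)C#C[Si](C)(C)C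
F6 | step 13 | analogue of 13 with (E)-hepta-1,6-dienyl at C4 | C=CCCC/C=C/[C@@](OC)([C@H](C)[C@@H](O)c1ccc(OC)c(OC)c1)C#C
F7 | step 13 | analogue of 14 with (E)-hepta-1,6-dienyl at C4 | C=CCCC/C=C/[C@@](OC)([C@H](C)[C@@H](OC(C)=O)c1ccc(OC)c(OC)c1)C#C
F8 | step 13 | analogue of 18 with (E)-hepta-1,6-dienyl at C4 | C=CCCC/C=C/[C@@](OC)([C@H](C)[C@@H](OC(C)=O)c1ccc(OC)c(OC)c1)C#CC(=O)C(=C)CC=C
F9 | step 13 | relay substrate, analogue of 19 with (E)-hepta-1,6-dienyl at C4 | C=CCCC/C=C/[C@@](OC)([C@H](C)[C@@H](OC(C)=O)c1ccc(OC)c(OC)c1)/C(OC)=C\C(=O)C(=C)CC=C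
F10 | step 12 | (1R,2R,3R)-1-(3,4-dimethoxyphenyl)-3-ethenyl-3-methoxy-2-methyl-6-oxodec-9-en-4-yn-1-yl acetate | C=C[C@@](OC)([C@H](C)[C@@H](OC(C)=O)c1ccc(OC)c(OC)c1)C#CC(=O)CCC=C
F11 | step 12 | (1R,2R,3R,4E)-1-(3,4-dimethoxyphenyl)-3-ethenyl-3,4-dimethoxy-2-methyl-6-oxodeca-4,9-dien-1-yl acetate | C=C[C@@](OC)([C@H](C)[C@@H](OC(C)=O)c1ccc(OC)c(OC)c1)/C(OC)=C\C(=O)CCC=C
F12 | step 12 | C1 trimethylsilyl dienol ether of F11 (Z at C1=C2) | C=C[C@@](OC)([C@H](C)[C@@H](OC(C)=O)c1ccc(OC)c(OC)c1)/C(OC)=C\C(O[Si](C)(C)C)=C\CC=C
F13 | step 12 | C2 (dimethylamino)methyl ketone (Mannich base, C2 epimers) | C=C[C@@](OC)([C@H](C)[C@@H](OC(C)=O)c1ccc(OC)c(OC)c1)/C(OC)=C\C(=O)C(CN(C)C)CC=C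
F14 | step 12 | methiodide of F13 | C=C[C@@](OC)([C@H](C)[C@@H](OC(C)=O)c1ccc(OC)c(OC)c1)/C(OC)=C\C(=O)C(C[N+](C)(C)C)CC=C.[I-]
F15 | step 5 | (2R,3R)-3-[(tert-butyldimethylsilyl)oxy]-3-(3,4-dimethoxyphenyl)-N-methoxy-N,2-dimethylpropanamide | CON(C)C(=O)[C@H](C)[C@@H](O[Si](C)(C)C(C)(C)C)c1ccc(OC)c(OC)c1
F16 | step 5 | (4R,5R)-5-[(tert-butyldimethylsilyl)oxy]-5-(3,4-dimethoxyphenyl)-4-methyl-1-(trimethylsilyl)pent-1-yn-3-one | C[Si](C)(C)C#CC(=O)[C@H](C)[C@@H](O[Si](C)(C)C(C)(C)C)c1ccc(OC)c(OC)c1
F17 | step 5 | analogue of 11 with OTBS in place of OSEM at C7 | C=C[C@@](O)([C@H](C)[C@@H](O[Si](C)(C)C(C)(C)C)c1ccc(OC)c(OC)c1)C#C[Si](C)(C)C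
F18 | step 5 | analogue of 12 with OTBS in place of OSEM at C7 | C=C[C@@](OC)([C@H](C)[C@@H](O[Si](C)(C)C(C)(C)C)c1ccc(OC)c(OC)c1)C#C[Si](C)(C)C
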